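The target is cut at C7=C8 into apo-8'-lycopenal and a C10 cyclopentane end group. In that ring (C2–C3–C4–C5–C6) the chain carbon C7 on C6 is cis to the C5 oxygen and trans to the isopropenyl carbon C1 on the neighbouring C2, so both carbon substituents can be added across a C6=C2 alkene from a silylmethyl tether on the C5 oxygen. A nickel-mediated radical cyclization/cross-coupling forms C6–C7 and C1–C2, closes a cis-fused oxasilolane and sets C6 and C2 from the linalool-derived C5 centre in one operation. Its precursor is the (bromomethyl)dimethylsilyl ether of (R)-1-methylcyclopent-2-en-1-ol, with 2-bromopropene as the partner.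

Key step: step 3

Remark: carotenoid numbering is used for the end group (ring C2–C3–C4–C5–C6, C1 = isopropenyl carbon, C7 = first chain carbon). The target is taken as the all-E (2R,5R,6S) isomer. The R centre of (R)-linalool maps unchanged onto C5 (R), and the descriptors of 2, 4, 6 and 19 are mutually consistent.
Remark: crocetindialdehyde and geranyl bromide are taken as purchased building blocks; all polyenes (from step 9 on) are handled under argon in the dark.

Step 1
Reactants: 1 (R)-linalool
Product: 2 (1R)-1-methylcyclopent-2-en-1-ol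
Conditions: second-generation Grubbs catalyst RuCl2(=CHPh)(H2IMes)(PCy3) (0.5 mol %), CH2Cl2, 40 °C, isobutene vented
Reagents that add atoms: none
Why: Ring-closing metathesis between the vinyl group and the trisubstituted alkene of this 1,6-diene expels isobutene and should close the cyclopentene without touching the tertiary carbinol centre, which therefore stays R.

Step 2
Reactants: 2 (1R)-1-methylcyclopent-2-en-1-ol; 3 (bromomethyl)chlorodimethylsilane
Product: 4 (bromomethyl)dimethyl{[(1R)-1-methylcyclopent-2-en-1-yl]oxy}silane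
Conditions: Et3N, DMAP (cat.), CH2Cl2, 0 → 25 °C; filtration through basic alumina
Reagents that add atoms: none
Why: O-Silylation of the tertiary alcohol at the Si–Cl bond (far more reactive than the C–Br bond) under amine/DMAP catalysis should install the silylmethyl bromide tether on the C5 oxygen.

Step 3
Reactants: 4 (bromomethyl)dimethyl{[(1R)-1-methylcyclopent-2-en-1-yl]oxy}silane; 5 2-bromopropene
Product: 6 (3aS,4R,6aR)-2,2,6a-trimethyl-4-(prop-1-en-2-yl)hexahydro-2H-cyclopenta[d][1,2]oxasilole
Conditions: NiBr2·glyme (5 mol %), 4,4'-di-tert-butyl-2,2'-bipyridine (6 mol %), Mn powder (3 equiv), 5 (3 equiv), DMA (0.05 M), 30 °C, sealed vessel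
Reagents that add atoms: none
Why: Proposed new method: manganese reduces the nickel precatalyst to low-valent nickel, which abstracts bromine from the Si–CH2Br group; the silylmethyl radical adds to C6, the secondary C2 radical is captured by the divalent isopropenylnickel bromide formed from 5 and zerovalent nickel, and reductive elimination from trivalent nickel forms C1–C2 before manganese reduces the nickel bromide again. The closest known reaction types are the tin hydride-mediated radical cyclization of bromomethylsilyl ethers of allylic alcohols and the nickel-catalysed reductive cyclization/cross-coupling of alkene-tethered alkyl bromides (for example bromoacetals) with alkenyl bromides; the new element is their merger on a silicon tether. The oxasilolane ring (C7–Si–O–C5–C6) closes in the 5-exo-trig mode. C6 is set by the tether, which reaches C6 only from the face of the C5 oxygen and can only give a cis-fused bicycle; C2 is set by approach of nickel to the convex face of that bicycle, anti to C7 and away from the SiMe2 group. The step needs 5-exo rather than 6-endo closure (the 6-endo path would have to bridge the cyclopentane), ring closure before nickel captures the first radical (helped by the fully substituted carbinol carbon, the two methyl groups on silicon, low nickel loading and dilution) and anti capture at C2, all of which rest on the short tether and the folded shape of the bicyclic radical.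

Step 4
Reactants: 6 (3aS,4R,6aR)-2,2,6a-trimethyl-4-(prop-1-en-2-yl)hexahydro-2H-cyclopenta[d][1,2]oxasilole
Product: 7 (1R,2R,3R)-2-(hydroxymethyl)-1-methyl-3-(prop-1-en-2-yl)cyclopentan-1-ol
Conditions: 30% H2O2, KF, KHCO3, THF/MeOH (1:1), 25 → 45 °C
Reagents that add atoms: hydrogen peroxide, OO
Why: Tamao–Fleming oxidation of the fluoride-activated cyclic siloxane should replace the C7–Si bond by C7–OH and free the C5 hydroxyl without touching a stereocentre or the isopropenyl group.

Step 5
Reactants: 7 (1R,2R,3R)-2-(hydroxymethyl)-1-methyl-3-(prop-1-en-2-yl)cyclopentan-1-ol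
Product: 8 (1R,2S,3R)-1-methyl-2-{[(1-phenyl-1H-tetrazol-5-yl)sulfanyl]methyl}-3-(prop-1-en-2-yl)cyclopentan-1-ol
Conditions: 1-phenyl-1H-tetrazole-5-thiol, PPh3, DIAD, THF, 0 → 25 °C
Reagents that add atoms: 1-phenyl-1H-tetrazole-5-thiol, Sc1nnnn1-c1ccccc1
Why: A Mitsunobu thioetherification should engage only the primary C7 hydroxyl, because the tertiary C5 alcohol cannot be activated and displaced under these conditions.

Step 6
Reactants: 8 (1R,2S,3R)-1-methyl-2-{[(1-phenyl-1H-tetrazol-5-yl)sulfanyl]methyl}-3-(prop-1-en-2-yl)cyclopentan-1-ol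
Product: 9 (1R,2S,3R)-1-methyl-2-{[(1-phenyl-1H-tetrazol-5-yl)sulfonyl]methyl}-3-(prop-1-en-2-yl)cyclopentan-1-ol
Conditions: (NH4)6Mo7O24·4H2O (10 mol %), 30% H2O2, EtOH, 0 → 25 °C
Reagents that add atoms: hydrogen peroxide, OO
Why: Molybdate-catalysed peroxide oxidation should take the sulfide to the sulfone while the unactivated 1,1-disubstituted alkene and the tertiary alcohol remain untouched.

Step 7
Reactants: 9 (1R,2S,3R)-1-methyl-2-{[(1-phenyl-1H-tetrazol-5-yl)sulfonyl]methyl}-3-(prop-1-en-2-yl)cyclopentan-1-ol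
Product: 10 5-({[(1S,2R,5R)-2-methyl-5-(prop-1-en-2-yl)-2-(triethylsilyloxy)cyclopentyl]methyl}sulfonyl)-1-phenyl-1H-tetrazole
Conditions: Et3SiOTf, 2,6-lutidine, CH2Cl2, −78 → 0 °C
Reagents that add atoms: triethylsilyl trifluoromethanesulfonate, CC[Si](CC)(CC)OS(=O)(=O)C(F)(F)F
Why: Silyl triflate silylation should cap the hindered tertiary hydroxyl, so that no alkoxide can attack the tetrazole ring when the sulfone is metalated in step 10.

Step 8
Reactants: 11 geranyl bromide
Product: 12 [(2E)-3,7-dimethylocta-2,6-dien-1-yl]triphenylphosphonium bromide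
Conditions: PPh3, toluene, 25 °C
Reagents that add atoms: triphenylphosphine, c1ccc(cc1)P(c1ccccc1)c1ccccc1
Why: Direct substitution of the primary allylic bromide by triphenylphosphine should give the phosphonium salt with the 2E geometry intact.

Step 9
Reactants: 12 [(2E)-3,7-dimethylocta-2,6-dien-1-yl]triphenylphosphonium bromide; 13 crocetindialdehyde
Product: 16 apo-8'-lycopenal (all-E C30 aldehyde), via geranylidene phosphorane 14 (not isolated), via 16Z isomer 15 (not isolated)
Conditions: 13 (3 equiv), NaOMe (slow addition), MeOH/CH2Cl2, 0 → 25 °C; then heptane, 80 °C; crystallization, recovery of excess 13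
Reagents that add atoms: none
Why: Wittig olefination of one formyl group, favoured by the excess of dialdehyde, should build the psi end, and the sterically hindered Z isomer at the new double bond should relax thermally to E.

Step 10
Reactants: 10 5-({[(1S,2R,5R)-2-methyl-5-(prop-1-en-2-yl)-2-(triethylsilyloxy)cyclopentyl]methyl}sulfonyl)-1-phenyl-1H-tetrazole; 16 apo-8'-lycopenal
Product: 18 C5-O-triethylsilyl ether of the all-E target, via potassium sulfonyl carbanion 17 (not isolated)
Conditions: KN(SiMe3)2, DME, −60 °C; then 16 in THF, −60 → 25 °C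
Reagents that add atoms: none
Why: Julia–Kocienski olefination (addition of the sulfonyl carbanion to the aldehyde, Smiles rearrangement, loss of sulfur dioxide and tetrazololate) should form C7=C8 with E geometry, and C6 is never acidic, so its configuration is kept.

Step 11
Reactants: 18 C5-O-triethylsilyl ether of the all-E target
Product: 19 (1R,2S,3R)-1-methyl-3-(prop-1-en-2-yl)-2-[(1E,3E,5E,7E,9E,11E,13E,15E,17E,19E)-3,7,12,16,20,24-hexamethylpentacosa-1,3,5,7,9,11,13,15,17,19,23-undecaen-1-yl]cyclopentan-1-ol (target, (2R,5R,6S) in carotenoid numbering)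
Conditions: Bu4NF, THF, 25 °C; crystallization
Reagents that add atoms: none
Why: Fluoride cleaves the tertiary silyl ether under non-acidic conditions that the polyene and the tertiary alcohol should tolerate.

Compound list
1 | (R)-linalool, (3R)-3,7-dimethylocta-1,6-dien-3-ol | C=C[C@](C)(O)CCC=C(C)C | starting material
2 | (1R)-1-methylcyclopent-2-en-1-ol | C[C@]1(O)C=CCC1 | intermediate
3 | (bromomethyl)chlorodimethylsilane | C[Si](C)(Cl)CBr | starting material
4 | (bromomethyl)dimethyl{[(1R)-1-methylcyclopent-2-en-1-yl]oxy}silane | C[C@]1(O[Si](C)(C)CBr)C=CCC1 | intermediate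
5 | 2-bromopropene | C=C(C)Br | starting material
6 | (3aS,4R,6aR)-2,2,6a-trimethyl-4-(prop-1-en-2-yl)hexahydro-2H-cyclopenta[d][1,2]oxasilole (cis-fused, isopropenyl trans to the CH2Si carbon) | C=C(C)[C@@H]1CC[C@@]2(C)O[Si](C)(C)C[C@@H]12 | intermediate
7 | (1R,2R,3R)-2-(hydroxymethyl)-1-methyl-3-(prop-1-en-2-yl)cyclopentan-1-ol | C=C(C)[C@@H]1CC[C@@](C)(O)[C@H]1CO | intermediate
8 | (1R,2S,3R)-1-methyl-2-{[(1-phenyl-1H-tetrazol-5-yl)sulfanyl]methyl}-3-(prop-1-en-2-yl)cyclopentan-1-ol | C=C(C)[C@@H]1CC[C@@](C)(O)[C@H]1CSc1nnnn1-c1ccccc1 | intermediate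
9 | (1R,2S,3R)-1-methyl-2-{[(1-phenyl-1H-tetrazol-5-yl)sulfonyl]methyl}-3-(prop-1-en-2-yl)cyclopentan-1-ol | C=C(C)[C@@H]1CC[C@@](C)(O)[C@H]1CS(=O)(=O)c1nnnn1-c1ccccc1 | intermediate
10 | 5-({[(1S,2R,5R)-2-methyl-5-(prop-1-en-2-yl)-2-(triethylsilyloxy)cyclopentyl]methyl}sulfonyl)-1-phenyl-1H-tetrazole | C=C(C)[C@@H]1CC[C@@](C)(O[Si](CC)(CC)CC)[C@H]1CS(=O)(=O)c1nnnn1-c1ccccc1 | intermediate
11 | geranyl bromide, (2E)-1-bromo-3,7-dimethylocta-2,6-diene | CC(C)=CCC/C(C)=C/CBr | starting material
12 | [(2E)-3,7-dimethylocta-2,6-dien-1-yl]triphenylphosphonium bromide | CC(C)=CCC/C(C)=C/C[P+](c1ccccc1)(c1ccccc1)c1ccccc1.[Br-] | intermediate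
13 | crocetindialdehyde, (2E,4E,6E,8E,10E,12E,14E)-2,6,11,15-tetramethylhexadeca-2,4,6,8,10,12,14-heptaenedial | O=C/C(C)=C/C=C/C(C)=C/C=C/C=C(C)/C=C/C=C(C)/C=O | starting material
14 | [(2E)-3,7-dimethylocta-2,6-dien-1-ylidene]triphenylphosphorane | CC(C)=CCC/C(C)=C/C=P(c1ccccc1)(c1ccccc1)c1ccccc1 | intermediate
15 | (2E,4E,6E,8E,10E,12E,14E,16Z,18E)-2,6,11,15,19,23-hexamethyltetracosa-2,4,6,8,10,12,14,16,18,22-decaenal | O=C/C(C)=C/C=C/C(C)=C/C=C/C=C(C)/C=C/C=C(C)/C=C\C=C(/C)CCC=C(C)C | intermediate
16 | apo-8'-lycopenal, (2E,4E,6E,8E,10E,12E,14E,16E,18E)-2,6,11,15,19,23-hexamethyltetracosa-2,4,6,8,10,12,14,16,18,22-decaenal | O=C/C(C)=C/C=C/C(C)=C/C=C/C=C(C)/C=C/C=C(C)/C=C/C=C(\C)CCC=C(C)C | intermediate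
17 | potassium salt of the sulfonyl-stabilized C7 carbanion of 10 | [K+].C=C(C)[C@@H]1CC[C@@](C)(O[Si](CC)(CC)CC)[C@H]1[CH-]S(=O)(=O)c1nnnn1-c1ccccc1 | intermediate
18 | triethyl({(1R,2S,3R)-1-methyl-2-[(1E,3E,5E,7E,9E,11E,13E,15E,17E,19E)-3,7,12,16,20,24-hexamethylpentacosa-1,3,5,7,9,11,13,15,17,19,23-undecaen-1-yl]-3-(prop-1-en-2-yl)cyclopentyl}oxy)silane | C=C(C)[C@@H]1CC[C@@](C)(O[Si](CC)(CC)CC)[C@H]1/C=C/C(C)=C/C=C/C(C)=C/C=C/C=C(C)/C=C/C=C(C)/C=C/C=C(\C)CCC=C(C)C | intermediate
19 | (1R,2S,3R)-1-methyl-3-(prop-1-en-2-yl)-2-[(1E,3E,5E,7E,9E,11E,13E,15E,17E,19E)-3,7,12,16,20,24-hexamethylpentacosa-1,3,5,7,9,11,13,15,17,19,23-undecaen-1-yl]cyclopentan-1-ol (CNP0222499.2) | C=C(C)[C@@H]1CC[C@@](C)(O)[C@H]1/C=C/C(C)=C/C=C/C(C)=C/C=C/C=C(C)/C=C/C=C(C)/C=C/C=C(\C)CCC=C(C)C | target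

Total step count: 11. Longest linear sequence: 9 steps (steps 1–7, 10 and 11); steps 8 and 9 form the second branch.

Steps most likely to fail

1. Step 3 (key step). The silylmethyl radical may be captured by nickel before it closes the ring, the C–Br bond may simply be reduced, or capture at C2 may occur from the concave face. The fallback keeps the silicon tether but uses known reaction types and a two-carbon surrogate for the isopropenyl group. It sets out from 4. Cobalt-catalysed radical cyclization/cross-coupling with [(trimethylsilyl)ethynyl]magnesium bromide (Co(acac)3, TMEDA, THF, 25 °C), a known reaction class for halides tethered to alkenes, should give (3aS,4R,6aR)-2,2,6a-trimethyl-4-[(trimethylsilyl)ethynyl]hexahydro-2H-cyclopenta[d][1,2]oxasilole F1. Tamao–Fleming oxidation (H2O2, KF, KHCO3, THF/MeOH), which should also remove the alkynyl silyl group, would give (1R,2R,3R)-3-ethynyl-2-(hydroxymethyl)-1-methylcyclopentan-1-ol F2. Zirconium-catalysed methylalumination of the terminal alkyne (Me3Al, Cp2ZrCl2, CH2Cl2, then water) should place the methyl group on the internal carbon and so give the isopropenyl group. The fallback comes back to the route at 7.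

2. Step 10. The hindered sulfonyl carbanion may add slowly to the polyenal, the metalated sulfone may condense with itself, or E selectivity at C7=C8 may erode. The fallback replaces the sulfone by a ring phosphonium salt and needs no protecting group. It sets out from 7. Iodination of the primary alcohol (I2, PPh3, imidazole, CH2Cl2, 0 °C) should give (1R,2S,3R)-2-(iodomethyl)-1-methyl-3-(prop-1-en-2-yl)cyclopentan-1-ol F3. Heating with PPh3 in MeCN should give {[(1S,2R,5R)-2-hydroxy-2-methyl-5-(prop-1-en-2-yl)cyclopentyl]methyl}triphenylphosphonium iodide F4. Two equivalents of NaN(SiMe3)2 in THF at −78 → 0 °C would form the sodium oxido ylide F5. Wittig reaction of this ylide with 16 is expected to give mainly the (7Z)-isomer of the target F6, and warming in heptane should isomerize this hindered Z bond to E. The fallback comes back to the route at 19.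

3. Step 9. Both formyl groups may be olefinated, the thermal Z to E isomerization at the new bond may stay incomplete, or the allylic ylide may react through its γ-carbon. The fallback uses a phosphonate carbanion, which gives the E alkene directly, in place of the ylide. It sets out from 11. Michaelis–Arbuzov reaction with triethyl phosphite (neat, 130 °C) should give diethyl [(2E)-3,7-dimethylocta-2,6-dien-1-yl]phosphonate F7. Horner–Wadsworth–Emmons olefination of excess 13 with its anion (NaN(SiMe3)2, THF, −78 → 25 °C) comes back to the route at 16.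

Further compounds
F1 | step 3 | (3aS,4R,6aR)-2,2,6a-trimethyl-4-[(trimethylsilyl)ethynyl]hexahydro-2H-cyclopenta[d][1,2]oxasilole | C[Si](C)(C)C#C[C@@H]1CC[C@@]2(C)O[Si](C)(C)C[C@@H]12
F2 | step 3 | (1R,2R,3R)-3-ethynyl-2-(hydroxymethyl)-1-methylcyclopentan-1-ol | C#C[C@@H]1CC[C@@](C)(O)[C@H]1CO
F3 | step 10 | (1R,2S,3R)-2-(iodomethyl)-1-methyl-3-(prop-1-en-2-yl)cyclopentan-1-ol | C=C(C)[C@@H]1CC[C@@](C)(O)[C@H]1CI
F4 | step 10 | {[(1S,2R,5R)-2-hydroxy-2-methyl-5-(prop-1-en-2-yl)cyclopentyl]methyl}triphenylphosphonium iodide | C=C(C)[C@@H]1CC[C@@](C)(O)[C@H]1C[P+](c1ccccc1)(c1ccccc1)c1ccccc1.[I-]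
F5 | step 10 | sodium oxido ylide of F4 | [Na+].C=C(C)[C@@H]1CC[C@@](C)([O-])[C@H]1C=P(c1ccccc1)(c1ccccc1)c1ccccc1
F6 | step 10 | (7Z)-isomer of the target (1Z in the side-chain numbering of 19) | C=C(C)[C@@H]1CC[C@@](C)(O)[C@H]1\C=C/C(C)=C/C=C/C(C)=C/C=C/C=C(C)/C=C/C=C(C)/C=C/C=C(\C)CCC=C(C)C
F7 | step 9 | diethyl [(2E)-3,7-dimethylocta-2,6-dien-1-yl]phosphonate | CC(C)=CCC/C(C)=C/CP(=O)(OCC)OCC
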